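The data were computed on assumed constants, and the scatter is random.

**Turnover count.** 98.3 turnovers per catalyst charged stand in the north-west run at 12.0 h. This turnover count, the usual turnover number, is product made per catalyst charged, and I read it as the number to watch.

all flasks: substrate 0.050 M; added ligand 0.17 mM
- north: coupling partner 0.060 M; free catalyst 0.25 mM; the very flask that is asked about, followed so far
- north-west: coupling partner 0.060 M; free catalyst 0.38 mM; run made earlier
- flask: coupling partner 0.0600 M; free catalyst 0.25 mM; time 12 h

| north: time / h | north: product / % | north-west: time / h | north-west: product / % |
|---|---|---|---|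
| 0.200 | 6.0 | 2.50 | 45.0 |
| 0.667 | 15.5 | 5.00 | 59.0 |
| 1.00 | 18.8 | 8.00 | 67.2 |
| 1.50 | 23.1 | 10.0 | 71.6 |
| 2.50 | 29.7 | 12.0 | 74.7 |

(standard deviation of a reading: 0.3 percentage points)

- the state of affairs at 12 h: stopped, and by what, or still going (no working catalyst is left / forward and back rates have come level / it is still moving / all of the substrate has reacted / the coupling partner has run out first)
- product at 12 h, in percent of the substrate charged

- the numbers in the tables scatter with a standard deviation of 0.3 percentage points
- the reaction counts as stopped when no species that holds the substrate changes by six tenths of a point or more over the second half of the time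

**Shared clock.** At 2.50 h the north-west run counts 59.2 and the north run 59.4, on the same ligand charge. I therefore let the asked flask, which is the north flask, carry the north-west count at 12 h, and that gives me 49.1% product.

**Turned round.** For all of the substrate to react, the asked flask needs a count of 200, twice the one I carry. A stop needs every species that holds the substrate, product among them, to stay inside the margin noted above over the whole second half. Yet the north-west rise from 10.0 h to 12.0 h, scaled to this catalyst charge, is 2 percentage points, so I say it is still moving.

**The forecast.** It says it is still moving and 55%, on the ground of a “surviving excess that keeps turning over”. Its yield stands above mine.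

**The flask.** It gives it is still moving and 50.4%.

    substrate ⇌ dormant form (K = 1.80, k = 0.00846 s⁻¹)
    coupling partner + free catalyst → catalyst intermediate A (k = 0.719 L mol⁻¹ s⁻¹)
    catalyst intermediate B → spent catalyst (k = 0.00191 s⁻¹)
    substrate + catalyst intermediate A ⇌ catalyst intermediate B (K = 10.1 L mol⁻¹, k = 449 L mol⁻¹ s⁻¹)
    catalyst intermediate B → free catalyst + product (k = 0.248 s⁻¹)
    free catalyst + added ligand ⇌ idle complex (K = 43000 L mol⁻¹, k = 3.97 L mol⁻¹ s⁻¹)

**Two exits.** Catalyst intermediate B gives free catalyst and product 130 times as fast as it gives spent catalyst. The asked flask stands at a count of 101 with 77.7% of its catalyst spent. With 0.20 M of substrate, my count of 98.3 gives 12.3%, and that neighbour flask gives 13.1%.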